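**Plan**

Numbering: O1, C2 (CH2), C3 (bears ring B), C4 (=CH), C4a, C5 (OMe), C6 (prenyl), C7 (OMe), C8, C8a; ring B carbons are primed.
Retrosynthesis: remove the two ring B acetates, then cut in turn C2–C3 of ring C, the C3–C1' bond, the O1–C2 ether bond, the C4=C3 alkene (methylenation), C4a–C4 (formyl) and C6–prenyl.
Enabling feature: C2 is a CH2 group on O1, so as a cation it is an oxocarbenium ion. C2=O1–C8a=C4a–C4=C3 then forms a 1-oxonia-hexatriene whose termini C2 and C3 are the atoms to be joined, and the charge produced at C4 is carried by O1, 5-OMe and 7-OMe of ring A.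
Forward: purchased ring A is prenylated at C6, formylated at C4a, methylenated and O-carboxymethylated. Purchased ring B is attached by a Heck reaction. Ring C is the only ring built, and it closes last by anodic decarboxylation.
Stereochemistry: the target has no stereocentre. The only stereo-element on the way is the E stilbene alkene, set by syn insertion and syn elimination in the Heck step, and it ends as the endocyclic C3=C4 bond.

Key step: step 10

Remark: the four numbered starting materials are taken as catalogue chemicals. Ring B comes from 4-bromoresorcinol because its bromine sits ortho to one hydroxyl and para to the other, which is the pattern needed at C1'.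

**Step 1**
Reactants: 1 3,5-dimethoxyphenol
Product: 2 (3,5-dimethoxyphenoxy)triisopropylsilane
Conditions: TIPSCl, imidazole, DMF, rt
Reagents that add atoms: triisopropylsilyl chloride, CC(C)[Si](Cl)(C(C)C)C(C)C
Why: Routine imidazole-promoted O-silylation of a phenol; the bulky, weakly coordinating TIPS ether removes the acidic proton and shields both neighbouring positions from the base of step 2.

**Step 2**
Reactants: 2 (3,5-dimethoxyphenoxy)triisopropylsilane; 3 prenyl bromide (1-bromo-3-methylbut-2-ene)
Product: 5 [3,5-dimethoxy-4-(3-methylbut-2-en-1-yl)phenoxy]triisopropylsilane, via aryllithium 4 (not isolated)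
Conditions: n-BuLi, THF, 0 °C to rt; then 3, −78 °C to rt
Reagents that add atoms: n-butyllithium, [Li]CCCC (supplies only the lithium of 4)
Why: Directed ortho-metalation, in which the carbon between the two methoxy groups is activated by both donors while the sites beside the hindered OTIPS group are not, followed by SN2 alkylation with the primary allylic bromide as is well known for 2,6-dimethoxyphenyllithium.

**Step 3**
Reactants: 5 [3,5-dimethoxy-4-(3-methylbut-2-en-1-yl)phenoxy]triisopropylsilane
Product: 6 3,5-dimethoxy-4-(3-methylbut-2-en-1-yl)phenol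
Conditions: TBAF, AcOH, THF, 0 °C
Reagents that add atoms: none
Why: Fluoride-induced cleavage of an aryl silyl ether, buffered with acetic acid so that the phenoxide is protonated as it forms; the alkene and the methyl ethers are inert.

**Step 4**
Reactants: 6 3,5-dimethoxy-4-(3-methylbut-2-en-1-yl)phenol
Product: 7 6-hydroxy-2,4-dimethoxy-3-(3-methylbut-2-en-1-yl)benzaldehyde
Conditions: MgCl2, Et3N, (CH2O)n, MeCN, reflux; then cold dilute HCl
Reagents that add atoms: paraformaldehyde (as formaldehyde), C=O
Why: Casnati-Skattebøl ortho-formylation, in which the magnesium phenoxide delivers formaldehyde only ortho to oxygen and a second formaldehyde oxidises the benzylic alkoxide by hydride transfer; para is blocked by prenyl and the two ortho sites are equivalent by symmetry, so only one aldehyde can form, and the non-acidic medium spares the prenyl group.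

**Step 5**
Reactants: 7 6-hydroxy-2,4-dimethoxy-3-(3-methylbut-2-en-1-yl)benzaldehyde
Product: 8 2-ethenyl-3,5-dimethoxy-4-(3-methylbut-2-en-1-yl)phenol
Conditions: MePPh3Br (2.5 equiv), KOt-Bu (2.4 equiv), THF, 0 °C to rt; aq NH4Cl; Et3N-washed silica
Reagents that add atoms: methyltriphenylphosphonium bromide, C[P+](c1ccccc1)(c1ccccc1)c1ccccc1.[Br-]
Why: Wittig methylenation of a salicylaldehyde with excess non-stabilised ylide, one equivalent of base being spent on the phenol; running it before O-alkylation avoids base-induced aldol closure of an ortho-formyl aryloxyacetate to a benzofuran.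

**Step 6**
Reactants: 8 2-ethenyl-3,5-dimethoxy-4-(3-methylbut-2-en-1-yl)phenol; 9 tert-butyl bromoacetate
Product: 10 tert-butyl 2-[2-ethenyl-3,5-dimethoxy-4-(3-methylbut-2-en-1-yl)phenoxy]acetate
Conditions: K2CO3, DMF, rt
Reagents that add atoms: none
Why: Williamson ether synthesis with a reactive α-bromo ester under mild carbonate conditions, which installs O1–C2 and the carboxyl carbon to be expelled later; the tert-butyl ester withstands the amine base and the heat of step 8.

**Step 7**
Reactants: 11 4-bromoresorcinol
Product: 12 4-bromobenzene-1,3-diyl diacetate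
Conditions: Ac2O, pyridine, rt
Reagents that add atoms: acetic anhydride, CC(=O)OC(C)=O
Why: Standard O-acetylation of a phenol; the acetates lower the donor strength of ring B for step 10 and come off under very mild conditions at the end.

**Step 8**
Reactants: 10 tert-butyl 2-[2-ethenyl-3,5-dimethoxy-4-(3-methylbut-2-en-1-yl)phenoxy]acetate; 12 4-bromobenzene-1,3-diyl diacetate
Product: 13 tert-butyl 2-{2-[(E)-2-(2,4-diacetoxyphenyl)ethenyl]-3,5-dimethoxy-4-(3-methylbut-2-en-1-yl)phenoxy}acetate
Conditions: Pd2(dba)3 (2.5 mol %), [HP(t-Bu)3]BF4 (10 mol %), Cy2NMe, 1,4-dioxane, 70 °C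
Reagents that add atoms: none
Why: Mizoroki-Heck arylation at the unhindered terminal carbon of the styrene, where syn insertion and syn β-hydride elimination give the E stilbene directly; the trisubstituted prenyl alkene is far less reactive, the hindered amine leaves the acetates alone, and the coupling avoids ylide chemistry, in which an ortho-acetoxybenzyl ylide would attack its own ester.

**Step 9**
Reactants: 13 tert-butyl 2-{2-[(E)-2-(2,4-diacetoxyphenyl)ethenyl]-3,5-dimethoxy-4-(3-methylbut-2-en-1-yl)phenoxy}acetate
Product: 15 2-{2-[(E)-2-(2,4-diacetoxyphenyl)ethenyl]-3,5-dimethoxy-4-(3-methylbut-2-en-1-yl)phenoxy}acetic acid, via trimethylsilyl ester 14 (not isolated)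
Conditions: TMSOTf, 2,6-lutidine, CH2Cl2, 0 °C; then pH 4 aqueous buffer
Reagents that add atoms: trimethylsilyl triflate, C[Si](C)(C)OS(=O)(=O)C(F)(F)F (supplies only the silyl group of 14)
Why: Silyl-triflate-mediated cleavage of a tert-butyl ester (O-silylation, E1 loss of isobutene, hydrolysis of the silyl ester on work-up) in a lutidine-buffered, proton-free medium, so that the acid-sensitive stilbene and prenyl alkenes see no strong acid and the base-labile acetates see no strong base.

**Step 10**
Reactants: 15 2-{2-[(E)-2-(2,4-diacetoxyphenyl)ethenyl]-3,5-dimethoxy-4-(3-methylbut-2-en-1-yl)phenoxy}acetic acid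
Product: 18 4-[5,7-dimethoxy-6-(3-methylbut-2-en-1-yl)-2H-chromen-3-yl]benzene-1,3-diyl diacetate (dehydroglyasperin D diacetate), via oxocarbenium ion 16 (not isolated), via C4 benzylic cation 17 (not isolated)
Conditions: graphite anode, Pt cathode, undivided cell, constant current (about 2 mA cm−2), 2.0–2.2 F mol−1; n-Bu4NPF6 (0.1 M), 2,6-di-tert-butyl-4-methylpyridine, 3 Å MS, CH2Cl2 (5 mM in 15), 0 °C, Ar
Reagents that add atoms: none
Why: Proposed new method: removal of two electrons at the carbon anode, either from the carboxylate or (pseudo-Kolbe) from the electron-rich ring A/stilbene π system with subsequent C–C fragmentation, expels CO2 and gives the aryloxymethyl radical, which is oxidised far below the working potential to the O1=C2 oxocarbenium ion 16. In 16 the array C2=O1–C8a=C4a–C4=C3 is a 1-oxonia-hexatriene that, thanks to the E alkene, carries only hydrogen on the inner side of C3, so C2 bonds to C3 in a disrotatory 6π closure (formally a 6-endo-trig Prins cyclisation) that forms ring C and cation 17. The hindered pyridine, too bulky to bind the unhindered CH2 terminus of 16, removes H3, which erases the only (transient, racemic) stereocentre and leaves the C3=C4 alkene conjugated with rings A and B at the oxidation level of the target, while the protons are discharged as H2 at the cathode. The closest known reaction types are the Hofer-Moest (non-Kolbe) electrolysis of aryloxy- and alkoxyacetic acids, where the same ions are caught by alcohols, the addition of anodically generated alkoxycarbenium ions to alkenes, and Lewis-acid Prins cyclisations; interception of a decarboxylatively formed aryloxymethyl cation by a tethered stilbene is the unprecedented element. The selectivity needed is C2–C3 (6-endo) over C2–C4 (5-exo) bonding, and the substrate secures it because the former places the charge on benzylic C4, whose ring carbon C4a has O1 and 5-OMe ortho and 7-OMe para, whereas the latter would place it on C3 beside a ring B made a poor donor by its two acetoxy groups. High dilution, molecular sieves and a weakly coordinating electrolyte suppress capture of 16 by carboxylate, water or a second arene, the isolated prenyl alkene is oxidised only at much higher potential, and the charge limit guards the product, which is about as oxidisable as 15.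

**Step 11**
Reactants: 18 4-[5,7-dimethoxy-6-(3-methylbut-2-en-1-yl)-2H-chromen-3-yl]benzene-1,3-diyl diacetate
Product: 19 dehydroglyasperin D, 4-[5,7-dimethoxy-6-(3-methylbut-2-en-1-yl)-2H-chromen-3-yl]benzene-1,3-diol
Conditions: K2CO3 (0.5 equiv), degassed MeOH, Ar, 0 °C; then pH 6 phosphate buffer
Reagents that add atoms: none
Why: Carbonate-catalysed transesterification (methanolysis) of aryl acetates, fast at 0 °C; exclusion of oxygen and a buffered quench protect the electron-rich resorcinol-isoflavene, and no other group in 18 reacts.

**Compound list**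

1 | 3,5-dimethoxyphenol | COc1cc(O)cc(OC)c1 | starting material
2 | (3,5-dimethoxyphenoxy)triisopropylsilane | COc1cc(O[Si](C(C)C)(C(C)C)C(C)C)cc(OC)c1 | intermediate
3 | prenyl bromide (1-bromo-3-methylbut-2-ene) | CC(C)=CCBr | starting material
4 | 2,6-dimethoxy-4-(triisopropylsilyloxy)phenyllithium | COc1cc(O[Si](C(C)C)(C(C)C)C(C)C)cc(OC)c1[Li] | intermediate
5 | [3,5-dimethoxy-4-(3-methylbut-2-en-1-yl)phenoxy]triisopropylsilane | COc1cc(O[Si](C(C)C)(C(C)C)C(C)C)cc(OC)c1CC=C(C)C | intermediate
6 | 3,5-dimethoxy-4-(3-methylbut-2-en-1-yl)phenol | COc1cc(O)cc(OC)c1CC=C(C)C | intermediate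
7 | 6-hydroxy-2,4-dimethoxy-3-(3-methylbut-2-en-1-yl)benzaldehyde | COc1cc(O)c(C=O)c(OC)c1CC=C(C)C | intermediate
8 | 2-ethenyl-3,5-dimethoxy-4-(3-methylbut-2-en-1-yl)phenol | COc1cc(O)c(C=C)c(OC)c1CC=C(C)C | intermediate
9 | tert-butyl bromoacetate | CC(C)(C)OC(=O)CBr | starting material
10 | tert-butyl 2-[2-ethenyl-3,5-dimethoxy-4-(3-methylbut-2-en-1-yl)phenoxy]acetate | COc1cc(OCC(=O)OC(C)(C)C)c(C=C)c(OC)c1CC=C(C)C | intermediate
11 | 4-bromoresorcinol | Oc1ccc(Br)c(O)c1 | starting material
12 | 4-bromobenzene-1,3-diyl diacetate | CC(=O)Oc1ccc(Br)c(OC(C)=O)c1 | intermediate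
13 | tert-butyl 2-{2-[(E)-2-(2,4-diacetoxyphenyl)ethenyl]-3,5-dimethoxy-4-(3-methylbut-2-en-1-yl)phenoxy}acetate | COc1cc(OCC(=O)OC(C)(C)C)c(/C=C/c2ccc(OC(C)=O)cc2OC(C)=O)c(OC)c1CC=C(C)C | intermediate
14 | trimethylsilyl ester of acid 15 | COc1cc(OCC(=O)O[Si](C)(C)C)c(/C=C/c2ccc(OC(C)=O)cc2OC(C)=O)c(OC)c1CC=C(C)C | intermediate
15 | 2-{2-[(E)-2-(2,4-diacetoxyphenyl)ethenyl]-3,5-dimethoxy-4-(3-methylbut-2-en-1-yl)phenoxy}acetic acid | COc1cc(OCC(=O)O)c(/C=C/c2ccc(OC(C)=O)cc2OC(C)=O)c(OC)c1CC=C(C)C | intermediate
16 | aryl(methylidene)oxonium (O1=C2 oxocarbenium) ion derived from 15 | COc1cc([O+]=C)c(/C=C/c2ccc(OC(C)=O)cc2OC(C)=O)c(OC)c1CC=C(C)C | intermediate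
17 | 3-(2,4-diacetoxyphenyl)-5,7-dimethoxy-6-(3-methylbut-2-en-1-yl)chroman-4-ylium, racemic at C3 | COc1cc2OCC([CH+]c2c(OC)c1CC=C(C)C)c1ccc(OC(C)=O)cc1OC(C)=O | intermediate
18 | dehydroglyasperin D diacetate | COc1cc2c(c(OC)c1CC=C(C)C)C=C(c1ccc(OC(C)=O)cc1OC(C)=O)CO2 | intermediate
19 | dehydroglyasperin D | COc1cc2c(c(OC)c1CC=C(C)C)C=C(c1ccc(O)cc1O)CO2 | target

Total step count: 11. Longest linear sequence: 10 (steps 1–6 and 8–11).

**Steps most likely to fail**

1. **Step 10.**
 - What may go wrong:
 - 5-exo cyclisation of the aryloxymethyl radical onto C4 before the second electron is removed;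
 - capture of the cation by carboxylate or traces of water;
 - further oxidation of the product at C2 towards the benzopyrylium level;
 - fouling of the anode by coupling of stilbene radical cations.
 - Fallback (known chemistry): ring C is closed at C3=C4 by olefin metathesis. It sets out from 8 and 12 and comes back at 18. Compound 8 is alkylated with 2,3-dibromopropene (K2CO3, acetone) to the 2-bromoallyl ether F1. Compound 12 undergoes Miyaura borylation (B2pin2, PdCl2(dppf), KOAc, dioxane, 80 °C) to the pinacol boronate F2. Suzuki coupling of the two (Pd(PPh3)4, anhydrous K3PO4, dioxane) should give the 2-arylallyl ether F3. Ring-closing metathesis with the second-generation Grubbs catalyst in CH2Cl2 then joins the vinyl group to the 1,1-disubstituted alkene, a closure known for isoflav-3-enes and tolerant of prenyl groups, and delivers 18.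

2. **Step 2.**
 - What may go wrong: incomplete lithiation, lithiation beside the silyl ether with oxygen-to-carbon silyl migration, or SN2' attack on the allylic bromide.
 - Fallback: the phenolic oxygen is introduced after the prenyl group. It sets out from 3 and comes back at 6, bypassing steps 1–3. Commercial 1,3-dimethoxybenzene is lithiated at its only doubly activated carbon (n-BuLi, THF) to 2,6-dimethoxyphenyllithium F4, which is alkylated with 3 to 1,3-dimethoxy-2-(3-methylbut-2-en-1-yl)benzene F5. Sterically governed C–H borylation ([Ir(OMe)(cod)]2, dtbpy, B2pin2, THF) at the one ring position without an ortho neighbour should give the aryl pinacol boronate F6. Oxidation with NaBO3·4H2O in THF/water gives 6.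

3. **Step 9.**
 - What may go wrong: protonation of the electron-rich stilbene or the prenyl alkene by adventitious triflic acid, E/Z scrambling, or loss of an acetate during work-up.
 - Fallback: the acid is liberated by saponification before ring B and its acetates arrive. It sets out from 8 and 12 and comes back at 15. Compound 8 is alkylated with methyl bromoacetate (K2CO3, acetone) to the methyl ester F7. LiOH in THF/water gives the styrene acid F8. The Heck coupling of step 8 is then run on F8 with 12 and one extra equivalent of Cy2NMe, the carboxylate being a spectator, to give 15 directly.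

**Further compounds**

F1 | step 10 | 1-(2-bromoprop-2-en-1-yloxy)-2-ethenyl-3,5-dimethoxy-4-(3-methylbut-2-en-1-yl)benzene | COc1cc(OCC(Br)=C)c(C=C)c(OC)c1CC=C(C)C
F2 | step 10 | 4-(4,4,5,5-tetramethyl-1,3,2-dioxaborolan-2-yl)benzene-1,3-diyl diacetate | CC(=O)Oc1ccc(B2OC(C)(C)C(C)(C)O2)c(OC(C)=O)c1
F3 | step 10 | 4-{3-[2-ethenyl-3,5-dimethoxy-4-(3-methylbut-2-en-1-yl)phenoxy]prop-1-en-2-yl}benzene-1,3-diyl diacetate | COc1cc(OCC(=C)c2ccc(OC(C)=O)cc2OC(C)=O)c(C=C)c(OC)c1CC=C(C)C
F4 | step 2 | 2,6-dimethoxyphenyllithium | COc1cccc(OC)c1[Li]
F5 | step 2 | 1,3-dimethoxy-2-(3-methylbut-2-en-1-yl)benzene | COc1cccc(OC)c1CC=C(C)C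
F6 | step 2 | 2-[3,5-dimethoxy-4-(3-methylbut-2-en-1-yl)phenyl]-4,4,5,5-tetramethyl-1,3,2-dioxaborolane | COc1cc(B2OC(C)(C)C(C)(C)O2)cc(OC)c1CC=C(C)C
F7 | step 9 | methyl 2-[2-ethenyl-3,5-dimethoxy-4-(3-methylbut-2-en-1-yl)phenoxy]acetate | COC(=O)COc1cc(OC)c(CC=C(C)C)c(OC)c1C=C
F8 | step 9 | 2-[2-ethenyl-3,5-dimethoxy-4-(3-methylbut-2-en-1-yl)phenoxy]acetic acid | OC(=O)COc1cc(OC)c(CC=C(C)C)c(OC)c1C=C
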